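**Plan**

1. Retrosynthesis first removes the O8 tiglate, the O6 acetate and the C4–C5 epoxide (made from the E-alkene under direction of the free 6-OH). This leaves a protected (1(10)E,4E)-germacradiene-6,8,9-triol.
2. Enabling feature: the ten-membered ring C1–C10 holds two E-trisubstituted alkene sites, C1=C10 and C4=C5 (the latter masked as the epoxide), lying 1,5 across the C5···C10 axis. Joining C5 to C10 in the reverse sense gives a trans-decalin (rings C1–C5/C10 and C5–C10) with boron on C4 and a mesylate on C1.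
3. The octalin is cut at C8=C9 (ring-closing metathesis, dihydroxylated afterwards), at C6–C7 (allylboration of a C5 aldehyde) and at C5–C6 (carbonylation of a C4=C5 enol triflate). Ring A is what remains of (S)-Wieland–Miescher ketone once its enone ring is degraded to a vinyl group.
4. Forward order: ring A with C10 → C4 methyl, C6, C7/C8 → ring B by metathesis → 8,9-diol → fragmentation opens the ten-membered ring → tigloylation, epoxidation, acetylation, desilylation.
5. Stereochemistry: C10 and the C1 carbinol (cis to C10–CH3, needed only for the fragmentation geometry) come from (S)-Wieland–Miescher ketone and its hydride reduction. C6/C7 come from a catalyst-controlled anti-allylboration, C8/C9 from OsO4 attack anti to C10–CH3 and C7–iPr, both E-alkenes from the trans-decalin geometry, and C4/C5 from the 6-OH-directed epoxidation.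

Key step: step 17

Remark: germacrane numbering (ring C1–C10, C14 on C10, C15 on C4, isopropyl on C7) is used for all intermediates, also before the ten-membered ring exists.
Assumption: the (S)-antipode of the phosphoric acid in step 9 is taken to send the allyl group to the Si face of the aldehyde, by analogy with aryl and alkenyl aldehydes.

**Route**

Step 1
Reactants: 1 (S)-Wieland–Miescher ketone
Product: 2 (4aS,5S)-5-hydroxy-4a-methyl-4,4a,5,6,7,8-hexahydronaphthalen-2(3H)-one
Conditions: NaBH4 (0.3 equiv), EtOH, −10 °C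
Reagents that add atoms: none
Why: Chemoselective borohydride reduction of the saturated ketone beside the enone, in which hydride should add to the face opposite the angular methyl and so set the C1 carbinol cis to C10–CH3.

Step 2
Reactants: 2 (4aS,5S)-5-hydroxy-4a-methyl-4,4a,5,6,7,8-hexahydronaphthalen-2(3H)-one
Product: 3 (4aS,5S)-5-[(tert-butyldimethylsilyl)oxy]-4a-methyl-4,4a,5,6,7,8-hexahydronaphthalen-2(3H)-one
Conditions: TBSCl, imidazole, DMF, 40 °C
Reagents that add atoms: tert-butyldimethylsilyl chloride, SMILES CC(C)(C)[Si](C)(C)Cl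
Why: Imidazole-promoted silylation of a secondary alcohol masks O1 for the oxidative and enolate steps that follow.

Step 3
Reactants: 3 (4aS,5S)-5-[(tert-butyldimethylsilyl)oxy]-4a-methyl-4,4a,5,6,7,8-hexahydronaphthalen-2(3H)-one
Product: 4 3-[(1R,2S)-2-[(tert-butyldimethylsilyl)oxy]-1-methyl-6-oxocyclohexyl]propanoic acid
Conditions: RuCl3·xH2O (2 mol %), NaIO4 (4.2 equiv), CCl4–MeCN–H2O, rt
Reagents that add atoms: sodium periodate, SMILES [Na+].[O-]I(=O)(=O)=O
Why: Ruthenium tetroxide cleavage of the enone C=C, in which the first-formed α-keto acid is decarboxylated oxidatively, should leave the C5 ketone and a propanoic acid chain on the untouched quaternary C10.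

Step 4
Reactants: 4 3-[(1R,2S)-2-[(tert-butyldimethylsilyl)oxy]-1-methyl-6-oxocyclohexyl]propanoic acid
Product: 5 (2R,3S)-3-[(tert-butyldimethylsilyl)oxy]-2-ethenyl-2-methylcyclohexan-1-one
Conditions: Pb(OAc)4 (1.5 equiv), Cu(OAc)2 (0.2 equiv), pyridine, benzene, 80 °C
Reagents that add atoms: none
Why: Kochi oxidative decarboxylation, in which the primary alkyl radical from the lead(IV) carboxylate is oxidised by copper(II) to the terminal alkene, turns the acid chain into the C10 vinyl group (C9=C8).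

Step 5
Reactants: 5 (2R,3S)-3-[(tert-butyldimethylsilyl)oxy]-2-ethenyl-2-methylcyclohexan-1-one
Product: 7 (2R,3S)-3-[(tert-butyldimethylsilyl)oxy]-2-ethenyl-2,6-dimethylcyclohexan-1-one (both epimers at the new methyl carbon), via lithium enolate 6 (not isolated)
Conditions: LDA, THF, −78 °C; MeI, −78 to 0 °C
Reagents that add atoms: iodomethane, SMILES CI (the lithium of 6 comes from LDA, SMILES [Li+].CC(C)[N-]C(C)C)
Why: Enolate alkylation at C4, the only enolisable position because C10 is quaternary, brings in C15, and the new stereocentre is irrelevant because C4 becomes sp2 in the next step.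

Step 6
Reactants: 7 (2R,3S)-3-[(tert-butyldimethylsilyl)oxy]-2-ethenyl-2,6-dimethylcyclohexan-1-one
Product: 9 (5S,6R)-5-[(tert-butyldimethylsilyl)oxy]-6-ethenyl-2,6-dimethylcyclohex-1-en-1-yl trifluoromethanesulfonate, via potassium enolate 8 (not isolated)
Conditions: KHMDS, THF, −78 to 0 °C; PhNTf2
Reagents that add atoms: N-phenylbis(trifluoromethanesulfonimide), SMILES O=S(=O)(N(c1ccccc1)S(=O)(=O)C(F)(F)F)C(F)(F)F (the potassium of 8 comes from KHMDS, SMILES [K+].C[Si](C)(C)[N-][Si](C)(C)C)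
Why: O-Triflation of the only possible, tetrasubstituted enolate fixes the C4=C5 double bond with its methyl group, as is usual for 2,2,6-trisubstituted cyclohexanones.

Step 7
Reactants: 9 (5S,6R)-5-[(tert-butyldimethylsilyl)oxy]-6-ethenyl-2,6-dimethylcyclohex-1-en-1-yl trifluoromethanesulfonate
Product: 10 (5S,6S)-5-[(tert-butyldimethylsilyl)oxy]-6-ethenyl-2,6-dimethylcyclohex-1-ene-1-carbaldehyde
Conditions: Pd(PPh3)4 (5 mol %), CO (1–3 atm), Bu3SnH (slow addition), THF, 50 °C
Reagents that add atoms: carbon monoxide, SMILES [C-]#[O+]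
Why: Palladium-catalysed reductive carbonylation (formylation) of a vinyl triflate with CO and tin hydride places C6 as an aldehyde on C5.

Step 8
Reactants: 11 4-methylpent-1-en-3-ol
Product: 12 4,4,5,5-tetramethyl-2-[(2E)-4-methylpent-2-en-1-yl]-1,3,2-dioxaborolane
Conditions: B2pin2, Pd(II) pincer catalyst (5 mol %), TsOH (5 mol %), DMSO–MeOH, 50 °C
Reagents that add atoms: bis(pinacolato)diboron, SMILES CC1(C)OB(OC1(C)C)B1OC(C)(C)C(C)(C)O1
Why: Palladium-catalysed borylation of an allylic alcohol through a π-allyl intermediate should deliver boron to the unhindered terminus and give the linear E-allylboronate.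

Step 9
Reactants: 10 (5S,6S)-5-[(tert-butyldimethylsilyl)oxy]-6-ethenyl-2,6-dimethylcyclohex-1-ene-1-carbaldehyde; 12 4,4,5,5-tetramethyl-2-[(2E)-4-methylpent-2-en-1-yl]-1,3,2-dioxaborolane
Product: 13 (1S,2S)-1-[(5S,6S)-5-[(tert-butyldimethylsilyl)oxy]-6-ethenyl-2,6-dimethylcyclohex-1-en-1-yl]-2-(propan-2-yl)but-3-en-1-ol
Conditions: (S)-TRIP phosphoric acid (10 mol %), 4 Å MS, toluene, −30 to 0 °C; aqueous work-up
Reagents that add atoms: none
Why: Chiral phosphoric acid-catalysed allylboration through a closed chair transition state, in which the E-boronate should give the anti O6/iPr relationship and the catalyst should direct attack to the Si face of the aldehyde, sets C6 and C7.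

Step 10
Reactants: 13 (1S,2S)-1-[(5S,6S)-5-[(tert-butyldimethylsilyl)oxy]-6-ethenyl-2,6-dimethylcyclohex-1-en-1-yl]-2-(propan-2-yl)but-3-en-1-ol
Product: 14 4-methoxybenzyl ether of 13
Conditions: NaH, PMBBr, Bu4NI (cat.), DMF, 0 °C to rt
Reagents that add atoms: 4-methoxybenzyl bromide, SMILES COc1ccc(CBr)cc1
Why: Williamson etherification of the hindered secondary alkoxide with a reactive benzylic bromide under iodide catalysis.

Step 11
Reactants: 14 4-methoxybenzyl ether of 13
Product: 15 tert-butyl{[(1S,5S,6S,8aS)-5-[(4-methoxybenzyl)oxy]-4,8a-dimethyl-6-(propan-2-yl)-1,2,3,5,6,8a-hexahydronaphthalen-1-yl]oxy}dimethylsilane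
Conditions: Grubbs second-generation catalyst (5 mol %), CH2Cl2 (5 mM), 40 °C
Reagents that add atoms: none
Why: Ring-closing metathesis of the two terminal vinyl groups closes ring B as a cyclohexene (C8=C9) with loss of ethene, while the tetrasubstituted C4=C5 bond is inert.

Step 12
Reactants: 15 tert-butyl{[(1S,5S,6S,8aS)-5-[(4-methoxybenzyl)oxy]-4,8a-dimethyl-6-(propan-2-yl)-1,2,3,5,6,8a-hexahydronaphthalen-1-yl]oxy}dimethylsilane
Product: 16 (1S,5S,6S,8aS)-5-[(4-methoxybenzyl)oxy]-4,8a-dimethyl-6-(propan-2-yl)-1,2,3,5,6,8a-hexahydronaphthalen-1-ol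
Conditions: TBAF, THF, 50 °C
Reagents that add atoms: none
Why: Fluoride cleavage of the silyl ether frees O1 and leaves the benzylic ether and both alkenes untouched.

Step 13
Reactants: 16 (1S,5S,6S,8aS)-5-[(4-methoxybenzyl)oxy]-4,8a-dimethyl-6-(propan-2-yl)-1,2,3,5,6,8a-hexahydronaphthalen-1-ol
Product: 17 (1S,5S,6S,8aS)-5-[(4-methoxybenzyl)oxy]-4,8a-dimethyl-6-(propan-2-yl)-1,2,3,5,6,8a-hexahydronaphthalen-1-yl methanesulfonate
Conditions: MsCl, Et3N, DMAP (cat.), CH2Cl2, 0 °C
Reagents that add atoms: methanesulfonyl chloride, SMILES CS(=O)(=O)Cl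
Why: Sulfonylation of the secondary alcohol gives a neopentyl-type mesylate that should resist substitution and elimination in the steps before the fragmentation.

Step 14
Reactants: 17 (1S,5S,6S,8aS)-5-[(4-methoxybenzyl)oxy]-4,8a-dimethyl-6-(propan-2-yl)-1,2,3,5,6,8a-hexahydronaphthalen-1-yl methanesulfonate
Product: 18 (1S,5S,6S,7S,8R,8aR)-7,8-dihydroxy-5-[(4-methoxybenzyl)oxy]-4,8a-dimethyl-6-(propan-2-yl)-1,2,3,5,6,7,8,8a-octahydronaphthalen-1-yl methanesulfonate
Conditions: OsO4 (2 mol %), NMO, acetone–H2O, rt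
Reagents that add atoms: N-methylmorpholine N-oxide, SMILES C[N+]1([O-])CCOCC1; water, SMILES O
Why: Upjohn dihydroxylation, in which OsO4 should prefer the cis-disubstituted C8=C9 bond over the hindered tetrasubstituted C4=C5 bond and add anti to C10–CH3 and C7–iPr, sets C8 and C9 as a cis-diol trans to the isopropyl group.

Step 15
Reactants: 18 (1S,5S,6S,7S,8R,8aR)-7,8-dihydroxy-5-[(4-methoxybenzyl)oxy]-4,8a-dimethyl-6-(propan-2-yl)-1,2,3,5,6,7,8,8a-octahydronaphthalen-1-yl methanesulfonate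
Product: 19 (1S,5S,6R,7S,8R,8aR)-8-hydroxy-5-[(4-methoxybenzyl)oxy]-4,8a-dimethyl-6-(propan-2-yl)-7-[(triethylsilyl)oxy]-1,2,3,5,6,7,8,8a-octahydronaphthalen-1-yl methanesulfonate
Conditions: TESCl (1.05 equiv), imidazole, CH2Cl2, −20 °C
Reagents that add atoms: chlorotriethylsilane, SMILES CC[Si](Cl)(CC)CC
Why: Kinetic monosilylation, in which the equatorial C8 hydroxyl should react before the axial C9 hydroxyl next to the quaternary carbon.

Step 16
Reactants: 19 (1S,5S,6R,7S,8R,8aR)-8-hydroxy-5-[(4-methoxybenzyl)oxy]-4,8a-dimethyl-6-(propan-2-yl)-7-[(triethylsilyl)oxy]-1,2,3,5,6,7,8,8a-octahydronaphthalen-1-yl methanesulfonate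
Product: 20 (1S,5S,6R,7S,8R,8aR)-8-[(tert-butyldimethylsilyl)oxy]-5-[(4-methoxybenzyl)oxy]-4,8a-dimethyl-6-(propan-2-yl)-7-[(triethylsilyl)oxy]-1,2,3,5,6,7,8,8a-octahydronaphthalen-1-yl methanesulfonate
Conditions: TBSOTf, 2,6-lutidine, CH2Cl2, 0 °C to rt
Reagents that add atoms: tert-butyldimethylsilyl trifluoromethanesulfonate, SMILES CC(C)(C)[Si](C)(C)OS(=O)(=O)C(F)(F)F
Why: Silyl triflate with a hindered pyridine base silylates the remaining hindered alcohol, which also blocks a competing Grob fragmentation of the 9-hydroxy-1-mesylate under the basic conditions of the next step.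

Step 17
Reactants: 20 (1S,5S,6R,7S,8R,8aR)-8-[(tert-butyldimethylsilyl)oxy]-5-[(4-methoxybenzyl)oxy]-4,8a-dimethyl-6-(propan-2-yl)-7-[(triethylsilyl)oxy]-1,2,3,5,6,7,8,8a-octahydronaphthalen-1-yl methanesulfonate
Product: 23 (1(10)E,4E,6R,7R,8S,9R)-9-[(tert-butyldimethylsilyl)oxy]-6-[(4-methoxybenzyl)oxy]-8-[(triethylsilyl)oxy]germacra-1(10),4-diene, via alkylborane 21 (not isolated), via sodium methoxyborate 22 (not isolated)
Conditions: BH3·THF (5 equiv), THF, 0 °C to rt; then NaOMe, MeOH, rt to 40 °C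
Reagents that add atoms: borane–tetrahydrofuran, SMILES [BH3-][O+]1CCCC1, and sodium methoxide, SMILES [Na+].[O-]C (boron and methoxide are found only in 21 and 22 and leave again)
Why: Hydroboration followed by boronate fragmentation (Marshall-type Grob fragmentation): borane should add syn across the tetrasubstituted C4=C5 bond from the face opposite the angular C10 methyl and the axial C6 ether, with boron going to C4 because C5 is flanked by the quaternary C10, to give trans-decalin 21. Methoxide turns 21 into borate 22, in which the equatorial C4–B bond, the C5–C10 fusion bond and the equatorial C1–OMs bond are antiperiplanar, so one concerted seven-centre fragmentation should form C4=C5 and C1=C10 while C5–C10 breaks. The closest known reaction type is the base-induced fragmentation of γ-sulfonyloxy alkylboranes made from octalin sulfonates, which gives (E,E)-cyclodeca-1,5-dienes. The ten-membered ring is not closed by bond formation but unveiled by cleaving the bond shared by the two six-membered rings, a ring expansion of the bicyclo[4.4.0] skeleton. No stereocentre is created, and the E geometry of both alkenes follows from the rigid chair–chair trans-decalin, in which C3/C6 and C2/C9 stand anti across the bonds that become double. The step needs boron on C4 on the face anti to the C10 methyl, which the angular methyl and the axial C6 OPMB should secure by blocking the other face, while the cis relation of C1–OMs and C10–CH3 set in step 1 keeps the leaving group equatorial.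

Step 18
Reactants: 23 (1(10)E,4E,6R,7R,8S,9R)-9-[(tert-butyldimethylsilyl)oxy]-6-[(4-methoxybenzyl)oxy]-8-[(triethylsilyl)oxy]germacra-1(10),4-diene
Product: 24 (1(10)E,4E,6R,7S,8S,9R)-9-[(tert-butyldimethylsilyl)oxy]-6-[(4-methoxybenzyl)oxy]germacra-1(10),4-dien-8-ol
Conditions: HF·pyridine, pyridine, THF, 0 °C
Reagents that add atoms: none
Why: Buffered HF–pyridine should cleave the triethylsilyl ether selectively beside the bulkier TBS ether, using the usual rate difference between the two silyl groups.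

Step 19
Reactants: 24 (1(10)E,4E,6R,7S,8S,9R)-9-[(tert-butyldimethylsilyl)oxy]-6-[(4-methoxybenzyl)oxy]germacra-1(10),4-dien-8-ol; 25 tiglic acid
Product: 27 (1(10)E,4E,6R,7R,8S,9R)-9-[(tert-butyldimethylsilyl)oxy]-6-[(4-methoxybenzyl)oxy]germacra-1(10),4-dien-8-yl (2E)-2-methylbut-2-enoate, via mixed anhydride 26 (not isolated)
Conditions: 25, 2,4,6-trichlorobenzoyl chloride, Et3N, THF, rt; then 24, DMAP, toluene, rt
Reagents that add atoms: 2,4,6-trichlorobenzoyl chloride, SMILES O=C(Cl)c1c(Cl)cc(Cl)cc1Cl (its aroyl group is found only in 26 and leaves again)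
Why: Yamaguchi esterification through the mixed anhydride acylates the hindered C8 alcohol under mild conditions that should keep the E geometry of the tiglate and avoid heating the Cope-prone diene.

Step 20
Reactants: 27 (1(10)E,4E,6R,7R,8S,9R)-9-[(tert-butyldimethylsilyl)oxy]-6-[(4-methoxybenzyl)oxy]germacra-1(10),4-dien-8-yl (2E)-2-methylbut-2-enoate
Product: 28 (1(10)E,4E,6R,7R,8S,9R)-9-[(tert-butyldimethylsilyl)oxy]-6-hydroxygermacra-1(10),4-dien-8-yl (2E)-2-methylbut-2-enoate
Conditions: DDQ, CH2Cl2–pH 7 buffer, 0 °C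
Reagents that add atoms: none
Why: Oxidative cleavage of the electron-rich 4-methoxybenzyl ether by DDQ under buffered conditions frees O6 without touching the silyl ether or the ester.

Step 21
Reactants: 28 (1(10)E,4E,6R,7R,8S,9R)-9-[(tert-butyldimethylsilyl)oxy]-6-hydroxygermacra-1(10),4-dien-8-yl (2E)-2-methylbut-2-enoate
Product: 29 (1(10)E,4R,5R,6S,7R,8S,9R)-9-[(tert-butyldimethylsilyl)oxy]-4,5-epoxy-6-hydroxygermacr-1(10)-en-8-yl (2E)-2-methylbut-2-enoate
Conditions: VO(acac)2 (5 mol %), t-BuOOH, CH2Cl2, 0 °C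
Reagents that add atoms: tert-butyl hydroperoxide, SMILES CC(C)(C)OO
Why: Vanadium-catalysed hydroxyl-directed epoxidation touches only C4=C5, the one alkene allylic to a free hydroxyl, and with H-6 held in the alkene plane by A(1,3) strain against the C4 methyl the oxygen should arrive on the outer face that carries O6, giving the threo (4R,5R) epoxy alcohol.

Step 22
Reactants: 29 (1(10)E,4R,5R,6S,7R,8S,9R)-9-[(tert-butyldimethylsilyl)oxy]-4,5-epoxy-6-hydroxygermacr-1(10)-en-8-yl (2E)-2-methylbut-2-enoate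
Product: 30 (1(10)E,4R,5R,6S,7R,8S,9R)-6-acetoxy-9-[(tert-butyldimethylsilyl)oxy]-4,5-epoxygermacr-1(10)-en-8-yl (2E)-2-methylbut-2-enoate
Conditions: Ac2O, pyridine, DMAP (cat.), CH2Cl2, rt
Reagents that add atoms: acetic anhydride, SMILES CC(=O)OC(C)=O
Why: DMAP-catalysed acylation of the secondary epoxy alcohol under basic, non-nucleophilic conditions that the epoxide should tolerate.

Step 23
Reactants: 30 (1(10)E,4R,5R,6S,7R,8S,9R)-6-acetoxy-9-[(tert-butyldimethylsilyl)oxy]-4,5-epoxygermacr-1(10)-en-8-yl (2E)-2-methylbut-2-enoate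
Product: 31 (1(10)E,4R,5R,6S,7S,8S,9R)-6-acetoxy-4,5-epoxy-9-hydroxygermacr-1(10)-en-8-yl (2E)-2-methylbut-2-enoate (CNP0163041.1)
Conditions: HF·pyridine, pyridine, THF, 0 °C to rt
Reagents that add atoms: none
Why: Fluoride cleavage of the TBS ether under buffered, non-basic conditions is chosen to avoid O8→O9 acyl migration and acid-promoted transannular opening of the epoxide.

**Compound list**

1 | (S)-(+)-Wieland–Miescher ketone, (8aS)-8a-methyl-3,4,8,8a-tetrahydronaphthalene-1,6(2H,7H)-dione | C[C@]12CCC(=O)C=C1CCCC2=O | starting material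
2 | (4aS,5S)-5-hydroxy-4a-methyl-4,4a,5,6,7,8-hexahydronaphthalen-2(3H)-one (OH cis to the angular methyl) | C[C@]12CCC(=O)C=C1CCC[C@@H]2O | intermediate
3 | (4aS,5S)-5-[(tert-butyldimethylsilyl)oxy]-4a-methyl-4,4a,5,6,7,8-hexahydronaphthalen-2(3H)-one | C[C@]12CCC(=O)C=C1CCC[C@@H]2O[Si](C)(C)C(C)(C)C | intermediate
4 | 3-[(1R,2S)-2-[(tert-butyldimethylsilyl)oxy]-1-methyl-6-oxocyclohexyl]propanoic acid | CC(C)(C)[Si](C)(C)O[C@H]1CCCC(=O)[C@]1(C)CCC(=O)O | intermediate
5 | (2R,3S)-3-[(tert-butyldimethylsilyl)oxy]-2-ethenyl-2-methylcyclohexan-1-one | CC(C)(C)[Si](C)(C)O[C@H]1CCCC(=O)[C@]1(C)C=C | intermediate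
6 | lithium enolate of 5 (formed in situ, not isolated) | [Li+].CC(C)(C)[Si](C)(C)O[C@H]1CCC=C([O-])[C@]1(C)C=C | intermediate
7 | (2R,3S)-3-[(tert-butyldimethylsilyl)oxy]-2-ethenyl-2,6-dimethylcyclohexan-1-one, both epimers at the new methyl carbon | CC(C)(C)[Si](C)(C)O[C@H]1CCC(C)C(=O)[C@]1(C)C=C | intermediate
8 | potassium enolate of 7 (formed in situ, not isolated) | [K+].CC(C)(C)[Si](C)(C)O[C@H]1CCC(C)=C([O-])[C@]1(C)C=C | intermediate
9 | (5S,6R)-5-[(tert-butyldimethylsilyl)oxy]-6-ethenyl-2,6-dimethylcyclohex-1-en-1-yl trifluoromethanesulfonate | CC(C)(C)[Si](C)(C)O[C@H]1CCC(C)=C(OS(=O)(=O)C(F)(F)F)[C@]1(C)C=C | intermediate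
10 | (5S,6S)-5-[(tert-butyldimethylsilyl)oxy]-6-ethenyl-2,6-dimethylcyclohex-1-ene-1-carbaldehyde | CC(C)(C)[Si](C)(C)O[C@H]1CCC(C)=C(C=O)[C@]1(C)C=C | intermediate
11 | 4-methylpent-1-en-3-ol (racemic) | CC(C)C(O)C=C | starting material
12 | 4,4,5,5-tetramethyl-2-[(2E)-4-methylpent-2-en-1-yl]-1,3,2-dioxaborolane | CC(C)/C=C/CB1OC(C)(C)C(C)(C)O1 | intermediate
13 | (1S,2S)-1-[(5S,6S)-5-[(tert-butyldimethylsilyl)oxy]-6-ethenyl-2,6-dimethylcyclohex-1-en-1-yl]-2-(propan-2-yl)but-3-en-1-ol (O6 and iPr anti) | CC(C)(C)[Si](C)(C)O[C@H]1CCC(C)=C([C@@H](O)[C@@H](C(C)C)C=C)[C@]1(C)C=C | intermediate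
14 | 4-methoxybenzyl ether of 13 | CC(C)(C)[Si](C)(C)O[C@H]1CCC(C)=C([C@@H](OCc2ccc(OC)cc2)[C@@H](C(C)C)C=C)[C@]1(C)C=C | intermediate
15 | tert-butyl{[(1S,5S,6S,8aS)-5-[(4-methoxybenzyl)oxy]-4,8a-dimethyl-6-(propan-2-yl)-1,2,3,5,6,8a-hexahydronaphthalen-1-yl]oxy}dimethylsilane | CC(C)(C)[Si](C)(C)O[C@H]1CCC(C)=C2[C@@H](OCc3ccc(OC)cc3)[C@@H](C(C)C)C=C[C@]12C | intermediate
16 | (1S,5S,6S,8aS)-5-[(4-methoxybenzyl)oxy]-4,8a-dimethyl-6-(propan-2-yl)-1,2,3,5,6,8a-hexahydronaphthalen-1-ol | O[C@H]1CCC(C)=C2[C@@H](OCc3ccc(OC)cc3)[C@@H](C(C)C)C=C[C@]12C | intermediate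
17 | (1S,5S,6S,8aS)-5-[(4-methoxybenzyl)oxy]-4,8a-dimethyl-6-(propan-2-yl)-1,2,3,5,6,8a-hexahydronaphthalen-1-yl methanesulfonate | CS(=O)(=O)O[C@H]1CCC(C)=C2[C@@H](OCc3ccc(OC)cc3)[C@@H](C(C)C)C=C[C@]12C | intermediate
18 | (1S,5S,6S,7S,8R,8aR)-7,8-dihydroxy-5-[(4-methoxybenzyl)oxy]-4,8a-dimethyl-6-(propan-2-yl)-1,2,3,5,6,7,8,8a-octahydronaphthalen-1-yl methanesulfonate | CS(=O)(=O)O[C@H]1CCC(C)=C2[C@@H](OCc3ccc(OC)cc3)[C@@H](C(C)C)[C@H](O)[C@H](O)[C@]12C | intermediate
19 | (1S,5S,6R,7S,8R,8aR)-8-hydroxy-5-[(4-methoxybenzyl)oxy]-4,8a-dimethyl-6-(propan-2-yl)-7-[(triethylsilyl)oxy]-1,2,3,5,6,7,8,8a-octahydronaphthalen-1-yl methanesulfonate | CS(=O)(=O)O[C@H]1CCC(C)=C2[C@@H](OCc3ccc(OC)cc3)[C@@H](C(C)C)[C@H](O[Si](CC)(CC)CC)[C@H](O)[C@]12C | intermediate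
20 | (1S,5S,6R,7S,8R,8aR)-8-[(tert-butyldimethylsilyl)oxy]-5-[(4-methoxybenzyl)oxy]-4,8a-dimethyl-6-(propan-2-yl)-7-[(triethylsilyl)oxy]-1,2,3,5,6,7,8,8a-octahydronaphthalen-1-yl methanesulfonate (Δ4-octalin, OMs cis to C10–CH3; precursor of the key step) | CS(=O)(=O)O[C@H]1CCC(C)=C2[C@@H](OCc3ccc(OC)cc3)[C@@H](C(C)C)[C@H](O[Si](CC)(CC)CC)[C@H](O[Si](C)(C)C(C)(C)C)[C@]12C | intermediate
21 | alkylborane from syn addition of H–BH2 to 20: trans-decalin with BH2 on C4 and H on C5, both anti to C10–CH3 (formed in situ, not isolated) | CS(=O)(=O)O[C@H]1CC[C@](C)(B)[C@H]2[C@@H](OCc3ccc(OC)cc3)[C@@H](C(C)C)[C@H](O[Si](CC)(CC)CC)[C@H](O[Si](C)(C)C(C)(C)C)[C@]12C | intermediate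
22 | sodium methoxyborate of 21 (formed in situ, not isolated) | [Na+].CS(=O)(=O)O[C@H]1CC[C@](C)([BH2-]OC)[C@H]2[C@@H](OCc3ccc(OC)cc3)[C@@H](C(C)C)[C@H](O[Si](CC)(CC)CC)[C@H](O[Si](C)(C)C(C)(C)C)[C@]12C | intermediate
23 | (1(10)E,4E,6R,7R,8S,9R)-9-[(tert-butyldimethylsilyl)oxy]-6-[(4-methoxybenzyl)oxy]-8-[(triethylsilyl)oxy]germacra-1(10),4-diene | CC[Si](CC)(CC)O[C@H]1[C@H](C(C)C)[C@H](OCc2ccc(OC)cc2)/C=C(\C)CC/C=C(\C)[C@H]1O[Si](C)(C)C(C)(C)C | intermediate
24 | (1(10)E,4E,6R,7S,8S,9R)-9-[(tert-butyldimethylsilyl)oxy]-6-[(4-methoxybenzyl)oxy]germacra-1(10),4-dien-8-ol | O[C@H]1[C@H](C(C)C)[C@H](OCc2ccc(OC)cc2)/C=C(\C)CC/C=C(\C)[C@H]1O[Si](C)(C)C(C)(C)C | intermediate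
25 | tiglic acid, (2E)-2-methylbut-2-enoic acid | C/C=C(\C)C(=O)O | starting material
26 | (2E)-2-methylbut-2-enoic 2,4,6-trichlorobenzoic anhydride (formed in situ, not isolated) | C/C=C(\C)C(=O)OC(=O)c1c(Cl)cc(Cl)cc1Cl | intermediate
27 | (1(10)E,4E,6R,7R,8S,9R)-9-[(tert-butyldimethylsilyl)oxy]-6-[(4-methoxybenzyl)oxy]germacra-1(10),4-dien-8-yl (2E)-2-methylbut-2-enoate | C/C=C(\C)C(=O)O[C@H]1[C@H](C(C)C)[C@H](OCc2ccc(OC)cc2)/C=C(\C)CC/C=C(\C)[C@H]1O[Si](C)(C)C(C)(C)C | intermediate
28 | (1(10)E,4E,6R,7R,8S,9R)-9-[(tert-butyldimethylsilyl)oxy]-6-hydroxygermacra-1(10),4-dien-8-yl (2E)-2-methylbut-2-enoate | C/C=C(\C)C(=O)O[C@H]1[C@H](C(C)C)[C@H](O)/C=C(\C)CC/C=C(\C)[C@H]1O[Si](C)(C)C(C)(C)C | intermediate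
29 | (1(10)E,4R,5R,6S,7R,8S,9R)-9-[(tert-butyldimethylsilyl)oxy]-4,5-epoxy-6-hydroxygermacr-1(10)-en-8-yl (2E)-2-methylbut-2-enoate | C/C=C(\C)C(=O)O[C@H]1[C@H](C(C)C)[C@H](O)[C@H]2O[C@]2(C)CC/C=C(\C)[C@H]1O[Si](C)(C)C(C)(C)C | intermediate
30 | (1(10)E,4R,5R,6S,7R,8S,9R)-6-acetoxy-9-[(tert-butyldimethylsilyl)oxy]-4,5-epoxygermacr-1(10)-en-8-yl (2E)-2-methylbut-2-enoate | C/C=C(\C)C(=O)O[C@H]1[C@H](C(C)C)[C@H](OC(C)=O)[C@H]2O[C@]2(C)CC/C=C(\C)[C@H]1O[Si](C)(C)C(C)(C)C | intermediate
31 | CNP0163041.1, (1(10)E,4R,5R,6S,7S,8S,9R)-6-acetoxy-4,5-epoxy-9-hydroxygermacr-1(10)-en-8-yl (2E)-2-methylbut-2-enoate | C/C=C(\C)C(=O)O[C@H]1[C@H](C(C)C)[C@H](OC(C)=O)[C@H]2O[C@]2(C)CC/C=C(\C)[C@H]1O | target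

**Step count and risks**

Total step count: 23. Longest linear sequence: 22 steps (1 → 31 through steps 1–7 and 9–23; step 8 is a one-step side branch).

Steps most likely to fail:

Step 17 (key step). Hydroboration of the hindered tetrasubstituted alkene may be slow, may occur from the wrong face, or may place boron on C5 under the inductive pull of the allylic C6 ether, so that no antiperiplanar boronate forms. The fallback puts boron on C4 by conjugate borylation at the C6 ketone oxidation level. Setting out from 20, DDQ would remove the PMB group to give the 6-hydroxy octalin F1, and Dess–Martin oxidation would give the Δ4-6-ketone F2. Copper-catalysed β-borylation (CuCl, Xantphos, NaOt-Bu, B2pin2, MeOH, THF) should then give the 4-pinacolboryl trans-decalone F3, with boron entering anti to the C10 methyl and the C5 α-stereocentre free to equilibrate. L-Selectride at −78 °C should attack C6 from the face opposite the two axial methyls to give the axial 4-pinacolboryl decalin-6-ol F4. NaOMe in MeOH would form the boronate and trigger the same antiperiplanar fragmentation to the 6-hydroxy germacradiene F5. PMB protection under neutral conditions (2-(4-methoxybenzyloxy)-4-methylquinoline, MeOTf, MgO) returns the route to 23.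

Step 9. The hindered tetrasubstituted enal may react sluggishly with the γ-branched boronate, and the phosphoric acid may then lose control of the aldehyde face or work against the existing C10 centre. The fallback is stoichiometric reagent control. (E)-4-Methylpent-2-ene would be metalated (n-BuLi, KOt-Bu, THF, −45 °C) to (E)-(4-methylpent-2-enyl)potassium F6. Transmetalation with (−)-B-methoxydiisopinocampheylborane and BF3·OEt2 at −78 °C would give B-[(E)-4-methylpent-2-enyl]diisopinocampheylborane F7. This should add to 10 through the same chair transition state on the Si face, and NaOH/H2O2 work-up returns the route to 13.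

Step 7. Tin hydride may reduce the vinylpalladium intermediate before CO insertion, so the triflate is lost as the simple alkene. The fallback adjusts the oxidation state after an alkoxycarbonylation. From 9, Pd(OAc)2/dppp, CO, MeOH, Et3N in DMF at 60 °C would give the methyl ester F8, DIBAL-H at −78 °C the allylic alcohol F9, and MnO2 in CH2Cl2 returns the route to 10.

**Further compounds**

F1 | step 17 | 6-hydroxy octalin mesylate (20 without the PMB group) | CS(=O)(=O)O[C@H]1CCC(C)=C2[C@@H](O)[C@@H](C(C)C)[C@H](O[Si](CC)(CC)CC)[C@H](O[Si](C)(C)C(C)(C)C)[C@]12C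
F2 | step 17 | Δ4-6-ketone (C6 ketone conjugated with C4=C5) | CS(=O)(=O)O[C@H]1CCC(C)=C2C(=O)[C@@H](C(C)C)[C@H](O[Si](CC)(CC)CC)[C@H](O[Si](C)(C)C(C)(C)C)[C@]12C
F3 | step 17 | 4-pinacolboryl trans-decalone (B on C4 anti to C10–CH3, H-5 trans to C10–CH3) | CS(=O)(=O)O[C@H]1CC[C@](C)(B3OC(C)(C)C(C)(C)O3)[C@H]2C(=O)[C@@H](C(C)C)[C@H](O[Si](CC)(CC)CC)[C@H](O[Si](C)(C)C(C)(C)C)[C@]12C
F4 | step 17 | 4-pinacolboryl trans-decalin-6-ol (axial 6-OH cis to iPr) | CS(=O)(=O)O[C@H]1CC[C@](C)(B3OC(C)(C)C(C)(C)O3)[C@H]2[C@@H](O)[C@@H](C(C)C)[C@H](O[Si](CC)(CC)CC)[C@H](O[Si](C)(C)C(C)(C)C)[C@]12C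
F5 | step 17 | (1(10)E,4E)-9-[(tert-butyldimethylsilyl)oxy]-8-[(triethylsilyl)oxy]germacra-1(10),4-dien-6-ol | CC[Si](CC)(CC)O[C@H]1[C@H](C(C)C)[C@H](O)/C=C(\C)CC/C=C(\C)[C@H]1O[Si](C)(C)C(C)(C)C
F6 | step 9 | (E)-(4-methylpent-2-enyl)potassium | [K+].[CH2-]/C=C/C(C)C
F7 | step 9 | B-[(E)-4-methylpent-2-enyl]diisopinocampheylborane from (−)-Ipc2BOMe | CC(C)/C=C/CB([C@@H]1C[C@@H]2C[C@H]([C@H]1C)C2(C)C)[C@@H]1C[C@@H]2C[C@H]([C@H]1C)C2(C)C
F8 | step 7 | methyl (5S,6S)-5-[(tert-butyldimethylsilyl)oxy]-6-ethenyl-2,6-dimethylcyclohex-1-ene-1-carboxylate | CC(C)(C)[Si](C)(C)O[C@H]1CCC(C)=C(C(=O)OC)[C@]1(C)C=C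
F9 | step 7 | [(5S,6S)-5-[(tert-butyldimethylsilyl)oxy]-6-ethenyl-2,6-dimethylcyclohex-1-en-1-yl]methanol | CC(C)(C)[Si](C)(C)O[C@H]1CCC(C)=C(CO)[C@]1(C)C=C
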